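In a one-step world the percentage of target at a given hour ignores the charge, so one first-order constant from any run would serve every flask.

| flask | substrate | remark | time |
|---|---|---|---|
| alder | 0.050 M | run made earlier |  |
| maple | 0.20 M | run made earlier |  |
| south-east | 0.099 M |  | 12 h |
| west | 0.099 M |  | 6.0 h |

- alder (time / h: target / %): 0.833: 1.2; 2.50: 4.5; 5.00: 9.5; 8.00: 19.3
- maple (time / h: target / %): 0.500: 0; 1.33: 8.1; 3.00: 30.8; 8.00: 71.9

(readings scatter by 1 percentage point)

- which one finishes higher in amount of target, in percent of the substrate charged ("neither" within 2 percentage points) (south-east / west / neither)
- amount of target at the end, in percent of the substrate charged, south-east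
- amount of target at the end, in percent of the substrate charged, west

- the numbers in the tables scatter with a standard deviation of 1 percentage point
- a reading or a percentage of target counts all its forms, free or not

Try that rule of thumb on maple. Between 3.00 h and 8.00 h, the logarithm of what is not yet target falls at 0.180 h⁻¹, and from 1.33 h to 3.00 h at a similar 0.170 h⁻¹. Now find the border with alder: its last two readings give 0.0382 h⁻¹, which is 0.212 of maple's constant, close to the charge ratio of 0.250. So the constant read on maple does not carry over to alder. Maple was already on its line at [target] = 16.2 mM, while alder ended at 9.65 mM, still below that mark.

Call 0.180 h⁻¹ the ceiling constant, a pseudo-first-order constant that you should expect only past that mark. For 0.099 M of substrate, the mark is 16.4 % of the charge. Alder passed that percentage by 8.00 h on half the charge, so I expect this charge to pass it before 6.0 h. My reckoning is then that, from 6.0 h to 12 h, what is not yet target shrinks to a third, which puts south-east above west. Watch for that slope.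

The forecast gives south-east, with 66 % for south-east and 27 % for west, on the ground “No loss of target is seen, so the longer run finishes higher”.

The flask gives 67.9 % for south-east and 38.0 % for west, so south-east finishes higher.

    substrate + target → 2 target (k = 0.290 M⁻¹ min⁻¹)
    substrate → target (k = 3.00 × 10⁻⁴ min⁻¹)
    target ⇌ isomer of the product (K = 1.90, k = 0.0360 min⁻¹)
    crystals ⇌ target, rate k4*(cs4 - [target]) while solid is left; crystals form when [target] > cs4 (solubility = 10.0 mM, k = 0.150 min⁻¹)

In south-east, target rises from 38.0 % at 6.00 h to 67.9 % at 12.0 h, so what is not target falls by a factor of 0.518, against the 0.340 I reckoned; substrate falls by a factor of 0.298, and isomer of the product stands at 20.8 % and then 19.9 %. Now take a neighbouring flask, the same as south-east but with 0.40 M of substrate, twice maple's charge. Carrying maple's last reading forward to 12 h with the ceiling constant gives 86.3 % target. That neighbouring flask ends at 12 h with 89.6 % target and 5.35 % of its substrate left.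

All runs come from a simulation for substances that don't exist, and the scatter is random.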